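## Retrosynthetic overview

- Numbering: ring C1 (C–OH), C2, C3, C4 (CMeBr), C5 (CHCl), C6; side chain C7 (=CH2), C8, C9, C10 (CHOH), C11 (isopropenyl carbon). Last events: removal of the C10 silyl ether, and anti bromochlorination of the C4=C5 ring alkene directed by the C1 alkoxide, which relays the C1 configuration to C5 and C4.
- C7=CH2 comes from a Wittig methylenation of ketone 14. The C7–C8 bond comes from Weinreb amide 8 and chiral Grignard reagent 13, whose C10 centre is set by Shi epoxidation of a prenyl-type bromide.
- The only ring, cyclohexene C1–C6, is formed in step 3: a one-pot [5+1] double alkylation of chiral glycolate dioxanone 4 (C1, C7) with (Z)-dibromide 3 (C2–C6). C1–C6 forms first, intermolecularly; the ring then closes through C1–C2.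
- Enabling feature: C1 is a fully substituted carbinol carbon whose ring neighbours C2 and C6 are both CH2 and whose exocyclic neighbour C7 is sp2. C1(OH)–C7 is therefore a masked glycolic acid alpha carbon that can be alkylated twice. C2–C3–C4(Me)=C5–C6 is a (Z)-isoprenoid chain whose cis geometry, needed for closure, comes from six-membered lactone 1. The temporary 1,4-dioxanone ring of 4 sets (S)-C1 and is then cleaved.

Key step: step 3

Assumption: 4 is taken as a purchasable reagent, and its enolate is taken to accept electrophiles anti to the axial methoxy group on the acetal carbon attached to the ring ether oxygen of the enolate, also in the ring-closing alkylation; if the sense were the reverse, the (5R,6R) enantiomer would be used.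

## Route

Step 1
Reactants: 1 4-methyl-5,6-dihydro-2H-pyran-2-one
Product: 2 (Z)-3-methylpent-2-ene-1,5-diol
Conditions: iBu2AlH (3 equiv), CH2Cl2, −78 → 0 °C; aq. potassium sodium tartrate
Reagents that add atoms: none
Why: Hydride 1,2-reduction of the unsaturated lactone opens the ring to the diol, and the cis alkene geometry is inherited from the six-membered ring of 1.

Step 2
Reactants: 2 (Z)-3-methylpent-2-ene-1,5-diol
Product: 3 (Z)-1,5-dibromo-3-methylpent-2-ene
Conditions: CBr4 (2.4 equiv), PPh3 (2.4 equiv), CH2Cl2, −20 → 0 °C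
Reagents that add atoms: carbon tetrabromide, BrC(Br)(Br)Br
Why: Double Appel reaction; both hydroxyls are activated at once by excess reagent and displaced by bromide in SN2 fashion without allylic transposition, so the (Z) geometry should be kept and cyclic ether formation outrun.

Step 3
Reactants: 4 (5S,6S)-5,6-dimethoxy-5,6-dimethyl-1,4-dioxan-2-one; 3 (Z)-1,5-dibromo-3-methylpent-2-ene
Product: 6 (2S,3S,6S)-2,3-dimethoxy-2,3,9-trimethyl-1,4-dioxaspiro[5.5]undec-8-en-5-one, via monoalkylated dioxanone 5 (not isolated)
Conditions: LiN(SiMe3)2 (1.05 equiv), THF, −78 °C; 3 (0.95 equiv), −78 → −50 °C; then LiN(SiMe3)2 (1.1 equiv), DMPU, −78 → 0 °C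
Reagents that add atoms: none
Why: The lithium enolate of 4 is alkylated at its alpha carbon (the future C1) by the allylic bromide end of 3 to give 5; a second equivalent of base regenerates the enolate, erasing the first stereocentre, and this enolate displaces the remaining primary bromide intramolecularly to form the C1–C2 bond. The closest known reaction type is the sequential double alkylation of butane-2,3-diacetal-protected glycolate lactones to quaternary alpha-hydroxy acids, and the spiroannulation of chiral glycine or glycolate enolates with dihalides. The cyclohexene ring closes in a 6-(enolexo)-exo-tet mode, which the (Z) C4=C5 bond makes possible by holding C2 and C6 on the same side. The new stereocentre C1 is controlled by the dioxanone ring: the axial methoxy group on the acetal carbon attached to the ring ether oxygen of the enolate shields one face, so the ring-closing carbon C2 enters anti to it and (S)-C1 should result. The step needs chemoselectivity between the two C–Br bonds, secured by allylic versus unactivated primary reactivity and by a slight deficit of 3, and facial selectivity in the second alkylation, secured by the rigid trans-diaxial dimethoxy acetal.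

Step 4
Reactants: 6 (2S,3S,6S)-2,3-dimethoxy-2,3,9-trimethyl-1,4-dioxaspiro[5.5]undec-8-en-5-one
Product: 7 methyl (1S)-1-hydroxy-4-methylcyclohex-3-ene-1-carboxylate
Conditions: (+)-10-camphorsulfonic acid (cat.), MeOH, rt → 50 °C
Reagents that add atoms: methanol, CO
Why: Acid-catalysed transacetalisation and transesterification (methanolysis) should release the auxiliary as its tetramethyl ketal and leave the quaternary C1 untouched, since no bond to C1 is broken.

Step 5
Reactants: 7 methyl (1S)-1-hydroxy-4-methylcyclohex-3-ene-1-carboxylate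
Product: 8 (1S)-1-hydroxy-N-methoxy-N,4-dimethylcyclohex-3-ene-1-carboxamide
Conditions: MeNH(OMe)·HCl, iPrMgCl, THF, −20 → 0 °C
Reagents that add atoms: N,O-dimethylhydroxylamine hydrochloride, CNOC.Cl
Why: Weinreb amide formation by aminolysis of the ester with the magnesium amide, which tolerates the tertiary hydroxyl as its magnesium alkoxide.

Step 6
Reactants: 9 5-bromo-2-methylpent-2-ene
Product: 10 (3R)-3-(2-bromoethyl)-2,2-dimethyloxirane
Conditions: 1,2:4,5-di-O-isopropylidene-β-D-erythro-2,3-hexodiulo-2,6-pyranose (D-fructose-derived ketone, 30 mol %), KHSO5 (as 2KHSO5·KHSO4·K2SO4), K2CO3, Bu4NHSO4, Na2B4O7 buffer, MeCN/CH2(OMe)2/H2O, 0 °C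
Reagents that add atoms: potassium peroxymonosulfate, [K+].[O-]S(=O)(=O)OO
Why: Shi asymmetric epoxidation; the chiral dioxirane transfers oxygen through a spiro transition state, and with the D-fructose-derived ketone an alkene R–CH=CMe2 should give the (R) epoxide, which sets C10.

Step 7
Reactants: 10 (3R)-3-(2-bromoethyl)-2,2-dimethyloxirane
Product: 11 (3R)-5-bromo-2-methylpent-1-en-3-ol
Conditions: Et2AlCl, lithium 2,2,6,6-tetramethylpiperidide, toluene, 0 °C
Reagents that add atoms: none
Why: Aluminium amide-promoted isomerisation of an epoxide to an allylic alcohol (syn β-elimination with the proton taken from a methyl of the gem-dimethyl carbon); the C10–O bond is not touched, so C10 stays (R).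

Step 8
Reactants: 11 (3R)-5-bromo-2-methylpent-1-en-3-ol
Product: 12 [(3R)-5-bromo-2-methylpent-1-en-3-yl]oxy(tert-butyl)dimethylsilane
Conditions: tBuMe2SiCl, imidazole, DMF, rt
Reagents that add atoms: tert-butyldimethylsilyl chloride, CC(C)(C)[Si](C)(C)Cl
Why: Standard silylation of a secondary alcohol; the silyl ether removes the directing ability of the C10 oxygen in step 11 and survives Grignard formation.

Step 9
Reactants: 12 [(3R)-5-bromo-2-methylpent-1-en-3-yl]oxy(tert-butyl)dimethylsilane; 8 (1S)-1-hydroxy-N-methoxy-N,4-dimethylcyclohex-3-ene-1-carboxamide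
Product: 14 (4R)-4-(tert-butyldimethylsilyloxy)-1-[(1S)-1-hydroxy-4-methylcyclohex-3-en-1-yl]-5-methylhex-5-en-1-one, via Grignard reagent 13 (not isolated)
Conditions: 12, Mg, THF, 40 °C; 8 pretreated with iPrMgCl (1.0 equiv), THF, −20 °C; combine, −20 °C → rt
Reagents that add atoms: none
Why: Grignard addition to a Weinreb amide should stop at the ketone because the magnesium-chelated tetrahedral intermediate survives until work-up, and the tertiary hydroxyl is first deprotonated to its magnesium alkoxide so that it consumes none of 13.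

Step 10
Reactants: 14 (4R)-4-(tert-butyldimethylsilyloxy)-1-[(1S)-1-hydroxy-4-methylcyclohex-3-en-1-yl]-5-methylhex-5-en-1-one
Product: 15 (1S)-1-[(5R)-5-(tert-butyldimethylsilyloxy)-6-methylhepta-1,6-dien-2-yl]-4-methylcyclohex-3-en-1-ol
Conditions: Ph3PCH3Br (3 equiv), KOtBu (3 equiv), THF, 0 → 50 °C
Reagents that add atoms: methyltriphenylphosphonium bromide, C[P+](c1ccccc1)(c1ccccc1)c1ccccc1.[Br-]
Why: Wittig methylenation with excess unstabilised ylide should convert the hindered ketone to the C7 methylene; the tertiary hydroxyl is carried as its alkoxide and no stereocentre is epimerisable.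

Step 11
Reactants: 15 (1S)-1-[(5R)-5-(tert-butyldimethylsilyloxy)-6-methylhepta-1,6-dien-2-yl]-4-methylcyclohex-3-en-1-ol
Product: 16 (1S,3S,4S)-4-bromo-1-[(5R)-5-(tert-butyldimethylsilyloxy)-6-methylhepta-1,6-dien-2-yl]-3-chloro-4-methylcyclohexan-1-ol
Conditions: ClTi(OiPr)3 (1.2 equiv), hexanes/CH2Cl2, rt; then N-bromosuccinimide (1.05 equiv), −20 °C
Reagents that add atoms: N-bromosuccinimide, O=C1CCC(=O)N1Br; chlorotitanium triisopropoxide, CC(C)O[Ti](Cl)(OC(C)C)OC(C)C
Why: Proposed new method: exchange of the C1 hydroxyl into ClTi(OiPr)3 gives a tertiary titanium alkoxide that sits axial on the half-chair (the large side chain is equatorial) and shields the upper face, so N-bromosuccinimide should form the bromonium ion on the lower face of the electron-rich trisubstituted C4=C5 bond, and the titanium-bound chloride is then delivered through a six-membered transition state to the proximal carbon C5 from the alkoxide face, an anti, trans-diaxial opening (Fürst–Plattner) that places Cl on C5 cis to the C1 oxygen and Br on C4 trans to it against the Markovnikov preference for attack at C4; the closest known reaction type is the titanium-alkoxide-directed bromochlorination of allylic alcohols with N-bromosuccinimide and ClTi(OiPr)3, where chloride is likewise delivered to the alkene carbon three atoms from oxygen, and the two 1,1-disubstituted alkenes, each deactivated by an allylic C–O bond, are expected to react much more slowly.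

Step 12
Reactants: 16 (1S,3S,4S)-4-bromo-1-[(5R)-5-(tert-butyldimethylsilyloxy)-6-methylhepta-1,6-dien-2-yl]-3-chloro-4-methylcyclohexan-1-ol
Product: 17 (1S,3S,4S)-4-bromo-3-chloro-1-[(5R)-5-hydroxy-6-methylhepta-1,6-dien-2-yl]-4-methylcyclohexan-1-ol
Conditions: HF·pyridine, pyridine, THF, 0 °C → rt
Reagents that add atoms: none
Why: Fluoride-mediated desilylation under buffered, weakly acidic conditions should free the C10 hydroxyl without E2 loss of HBr from the tertiary bromide or ionisation of the tertiary allylic alcohol.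

## Compound list

1 | 4-methyl-5,6-dihydro-2H-pyran-2-one | CC1=CC(=O)OCC1 | starting material
2 | (Z)-3-methylpent-2-ene-1,5-diol | OC/C=C(C)\CCO | intermediate
3 | (Z)-1,5-dibromo-3-methylpent-2-ene | BrC/C=C(C)\CCBr | intermediate
4 | (5S,6S)-5,6-dimethoxy-5,6-dimethyl-1,4-dioxan-2-one | O=C1CO[C@](C)(OC)[C@@](C)(OC)O1 | starting material
5 | (3R,5S,6S)-3-[(Z)-5-bromo-3-methylpent-2-en-1-yl]-5,6-dimethoxy-5,6-dimethyl-1,4-dioxan-2-one | O=C1[C@@H](C/C=C(C)\CCBr)O[C@](C)(OC)[C@@](C)(OC)O1 | intermediate
6 | (2S,3S,6S)-2,3-dimethoxy-2,3,9-trimethyl-1,4-dioxaspiro[5.5]undec-8-en-5-one | O=C1[C@]2(CC=C(C)CC2)O[C@](C)(OC)[C@@](C)(OC)O1 | intermediate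
7 | methyl (1S)-1-hydroxy-4-methylcyclohex-3-ene-1-carboxylate | COC(=O)[C@]1(O)CCC(C)=CC1 | intermediate
8 | (1S)-1-hydroxy-N-methoxy-N,4-dimethylcyclohex-3-ene-1-carboxamide | CON(C)C(=O)[C@]1(O)CCC(C)=CC1 | intermediate
9 | 5-bromo-2-methylpent-2-ene | CC(C)=CCCBr | starting material
10 | (3R)-3-(2-bromoethyl)-2,2-dimethyloxirane | CC1(C)O[C@@H]1CCBr | intermediate
11 | (3R)-5-bromo-2-methylpent-1-en-3-ol | C=C(C)[C@H](O)CCBr | intermediate
12 | [(3R)-5-bromo-2-methylpent-1-en-3-yl]oxy(tert-butyl)dimethylsilane | C=C(C)[C@H](O[Si](C)(C)C(C)(C)C)CCBr | intermediate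
13 | [(3R)-3-(tert-butyldimethylsilyloxy)-4-methylpent-4-en-1-yl]magnesium bromide | C=C(C)[C@H](O[Si](C)(C)C(C)(C)C)CC[Mg]Br | intermediate
14 | (4R)-4-(tert-butyldimethylsilyloxy)-1-[(1S)-1-hydroxy-4-methylcyclohex-3-en-1-yl]-5-methylhex-5-en-1-one | C=C(C)[C@H](O[Si](C)(C)C(C)(C)C)CCC(=O)[C@]1(O)CCC(C)=CC1 | intermediate
15 | (1S)-1-[(5R)-5-(tert-butyldimethylsilyloxy)-6-methylhepta-1,6-dien-2-yl]-4-methylcyclohex-3-en-1-ol | C=C(C)[C@H](O[Si](C)(C)C(C)(C)C)CCC(=C)[C@]1(O)CCC(C)=CC1 | intermediate
16 | (1S,3S,4S)-4-bromo-1-[(5R)-5-(tert-butyldimethylsilyloxy)-6-methylhepta-1,6-dien-2-yl]-3-chloro-4-methylcyclohexan-1-ol | C=C(C)[C@H](O[Si](C)(C)C(C)(C)C)CCC(=C)[C@]1(O)CC[C@](C)(Br)[C@@H](Cl)C1 | intermediate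
17 | (1S,3S,4S)-4-bromo-3-chloro-1-[(5R)-5-hydroxy-6-methylhepta-1,6-dien-2-yl]-4-methylcyclohexan-1-ol | C=C(C)[C@H](O)CCC(=C)[C@]1(O)CC[C@](C)(Br)[C@@H](Cl)C1 | target

## Step count and risks

Total step count: 12. Longest linear sequence: 9 steps (steps 1, 2, 3, 4, 5, 9, 10, 11, 12).

Steps most likely to fail:

**Step 11 (proposed new method).** The chloride may open the bromonium ion at the tertiary carbon C4 (Markovnikov opening) instead of C5. The C1 alkoxide oxygen may itself attack the bromonium ion to give a bridged bromo ether. The allylic 1,1-disubstituted alkene next to C1 may also be halogenated. Fallback, from 15 to 17, with known reactions and purely steric and stereoelectronic control: the tertiary hydroxyl is silylated (Et3SiOTf, 2,6-lutidine, CH2Cl2, −78 °C) to the C1 triethylsilyl ether F1. Undirected anti addition of BrCl (Bu4NBrCl2, CH2Cl2, −78 → 0 °C) follows; the axial silyloxy group hinders the upper face, so the bromonium ion should form on the lower face, and trans-diaxial opening at C5 is expected, as in the classical diaxial bromochlorination of rigid 1-methylcyclohexene-type alkenes. This should give the bis-silyl bromochloride F2, with the regioisomer removed by chromatography. HF·pyridine then removes both silyl groups and gives 17 directly.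

**Step 3 (key step).** The ring-closing alkylation may show poor facial selectivity, the homoallylic bromide may lose HBr by E2, or a second molecule of 3 may be alkylated intermolecularly. Fallback, from 3 to 7, replacing acetal-shielding control by self-regeneration of stereocentres: the enantiomeric auxiliary (5R,6R)-5,6-dimethoxy-5,6-dimethyl-1,4-dioxan-2-one F3 is monoalkylated with 3 (LiN(SiMe3)2, 1 equiv, THF, −78 °C) and the (3S)-monoalkylated dioxanone F4 is isolated. Hydrolysis (CF3CO2H/H2O) gives (2S,4Z)-7-bromo-2-hydroxy-5-methylhept-4-enoic acid F5. Condensation with pivalaldehyde (p-toluenesulfonic acid cat., pentane, water removal) gives the cis-dioxolanone (2S,5S)-5-[(Z)-5-bromo-3-methylpent-2-en-1-yl]-2-tert-butyl-1,3-dioxolan-4-one F6. Its enolate (LiN(SiMe3)2, THF/DMPU, −78 → −20 °C) closes the C1–C2 bond anti to the tert-butyl group to give the spiro-dioxolanone (2S,5S)-2-tert-butyl-8-methyl-1,3-dioxaspiro[4.5]dec-7-en-4-one F7. Methanolysis (K2CO3, MeOH) returns to 7.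

**Step 10.** Olefination of the hindered ketone that carries an alkoxide may be slow, and on heating in base an alpha-ketol rearrangement may compete. Fallback, from 14 to 15, by addition and elimination instead of an ylide (Peterson olefination): Me3SiCH2MgCl with anhydrous CeCl3 (THF, −78 → 0 °C) adds to the ketone to give the β-hydroxysilane (5R)-5-(tert-butyldimethylsilyloxy)-2-[(1S)-1-hydroxy-4-methylcyclohex-3-en-1-yl]-6-methyl-1-(trimethylsilyl)hept-6-en-2-ol F8, as a mixture of epimers at the new carbinol carbon, which is of no consequence. KH (THF, 0 °C → rt) then effects syn elimination to 15.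

Further compounds
F1 | step 11 | triethyl({(1S)-1-[(5R)-5-(tert-butyldimethylsilyloxy)-6-methylhepta-1,6-dien-2-yl]-4-methylcyclohex-3-en-1-yl}oxy)silane | C=C(C)[C@H](O[Si](C)(C)C(C)(C)C)CCC(=C)[C@]1(O[Si](CC)(CC)CC)CCC(C)=CC1
F2 | step 11 | triethyl({(1S,3S,4S)-4-bromo-1-[(5R)-5-(tert-butyldimethylsilyloxy)-6-methylhepta-1,6-dien-2-yl]-3-chloro-4-methylcyclohexyl}oxy)silane | C=C(C)[C@H](O[Si](C)(C)C(C)(C)C)CCC(=C)[C@]1(O[Si](CC)(CC)CC)CC[C@](C)(Br)[C@@H](Cl)C1
F3 | step 3 | (5R,6R)-5,6-dimethoxy-5,6-dimethyl-1,4-dioxan-2-one | O=C1CO[C@@](C)(OC)[C@](C)(OC)O1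
F4 | step 3 | (3S,5R,6R)-3-[(Z)-5-bromo-3-methylpent-2-en-1-yl]-5,6-dimethoxy-5,6-dimethyl-1,4-dioxan-2-one | O=C1[C@H](C/C=C(C)\CCBr)O[C@@](C)(OC)[C@](C)(OC)O1
F5 | step 3 | (2S,4Z)-7-bromo-2-hydroxy-5-methylhept-4-enoic acid | OC(=O)[C@@H](O)C/C=C(C)\CCBr
F6 | step 3 | (2S,5S)-5-[(Z)-5-bromo-3-methylpent-2-en-1-yl]-2-tert-butyl-1,3-dioxolan-4-one | O=C1O[C@@H](C(C)(C)C)O[C@H]1C/C=C(C)\CCBr
F7 | step 3 | (2S,5S)-2-tert-butyl-8-methyl-1,3-dioxaspiro[4.5]dec-7-en-4-one | O=C1O[C@@H](C(C)(C)C)O[C@@]12CC=C(C)CC2
F8 | step 10 | (5R)-5-(tert-butyldimethylsilyloxy)-2-[(1S)-1-hydroxy-4-methylcyclohex-3-en-1-yl]-6-methyl-1-(trimethylsilyl)hept-6-en-2-ol | C=C(C)[C@H](O[Si](C)(C)C(C)(C)C)CCC(O)(C[Si](C)(C)C)[C@]1(O)CCC(C)=CC1
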